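The route rests on cutting C8–C9 and re-joining C1–C6, which folds the ten-membered carbocycle (C1–C10) back to a cyclohexene. The arc C1–C6 of the target, with its cis C4–C5 oxirane, cis C2=C3 alkene and C4 methyl, is a p-menthane ring obtainable from (R)-carvone. The C1–C10 unit is ring-trans, which is what a chair Cope shift delivers. One anionic oxy-Cope rearrangement therefore expands the six-membered ring by four atoms, forms C8–C9, fixes C8, creates the C1=C10 alkene and leaves a C6 ketone that enolises only toward C7. Its precursor is a trans-1,2-dialkenyl epoxycyclohexenol with an E 4-methoxybenzyl enol ether on the C6 carbinol and a silyloxymethyl-vinyl group on C1.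

Key step: step 15

Remark: locants are those of the final germacranolide, also in the six-membered precursors (ring C1–C6, C14 on C10, C15 on C4); β is the face of the six-membered ring that carries the C1 side chain, α the opposite face.

Step 1
Reactants: 1 4-methoxybenzyl alcohol; 2 trichloroethylene
Product: 4 (E)-1,2-dichlorovinyl 4-methoxybenzyl ether, via dichloroacetylene 3 (not isolated)
Conditions: KH, THF, −50 °C to rt
Reagents that add atoms: none
Why: Base-induced dehydrochlorination of 2 gives dichloroacetylene, to which the alkoxide adds in anti fashion (elimination–addition, the standard entry to 1,2-dichlorovinyl ethers).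

Step 2
Reactants: 4 (E)-1,2-dichlorovinyl 4-methoxybenzyl ether
Product: 6 4-methoxybenzyl ethynyl ether, via lithium alkoxyacetylide 5 (not isolated)
Conditions: n-BuLi (2.2 equiv), THF, −78 to −40 °C; H2O quench at −78 °C; kept cold
Reagents that add atoms: none
Why: Dehydrochlorination followed by chlorine–lithium exchange gives the acetylide, whose protonation furnishes the terminal ynol ether, which is used at once because benzylic ynol ethers rearrange on warming.

Step 3
Reactants: 6 4-methoxybenzyl ethynyl ether
Product: 8 (E)-1-iodo-2-(4-methoxybenzyloxy)ethene, via alkenylzirconocene chloride 7 (not isolated)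
Conditions: Cp2Zr(H)Cl, THF, 0 °C to rt; iodine, −78 to 0 °C
Reagents that add atoms: iodine, [I][I]
Why: Hydrozirconation adds H and Zr syn with the metal on the terminal carbon, and iodinolysis with retention fixes the E geometry of the later C7=C8 enol ether.

Step 4
Reactants: 9 ethyl bromopyruvate
Product: 10 ethyl 3-acetoxy-2-oxopropanoate
Conditions: KOAc, acetone, 0 °C to rt
Reagents that add atoms: potassium acetate, CC(=O)[O-].[K+]
Why: SN2 displacement at the carbonyl-activated primary bromide installs the C13 acetate before the fragment is joined.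

Step 5
Reactants: 11 (R)-(−)-carvone
Product: 12 (R)-10-chlorocarvone
Conditions: Ca(OCl)2, solid CO2, CH2Cl2/H2O, 0 °C
Reagents that add atoms: calcium hypochlorite, [Ca+2].[O-]Cl.[O-]Cl
Why: Ene-type allylic chlorination by HOCl attacks only the electron-rich 1,1-disubstituted alkene, since the enone alkene is deactivated, and leaves the C1 stereocentre untouched.

Step 6
Reactants: 12 (R)-10-chlorocarvone
Product: 13 (R)-10-acetoxycarvone
Conditions: KOAc, n-Bu4NI (cat.), DMF, 60 °C
Reagents that add atoms: potassium acetate, CC(=O)[O-].[K+]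
Why: Iodide-catalysed SN2 displacement of the primary allylic chloride places the C14 oxygen.

Step 7
Reactants: 13 (R)-10-acetoxycarvone
Product: 14 3α,4α-epoxy-14-hydroxy-5-ketone (oxirane trans to the side chain)
Conditions: 30% H2O2, NaOH (1.2 equiv), MeOH, 0 °C
Reagents that add atoms: hydrogen peroxide, OO
Why: In this Weitz–Scheffer epoxidation hydroperoxide adds axially to C3 anti to the C1 side chain, so the oxirane closes on the α face, and the same alkaline medium saponifies the acetate.

Step 8
Reactants: 14 3α,4α-epoxy-14-hydroxy-5-ketone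
Product: 15 14-O-TBS ether of 14
Conditions: TBSCl, imidazole, CH2Cl2, rt
Reagents that add atoms: tert-butyldimethylsilyl chloride, CC(C)(C)[Si](C)(C)Cl
Why: Standard silylation of the only hydroxyl gives a group that survives the bases, hydrides and DDQ used later and is removed last with fluoride.

Step 9
Reactants: 15 14-O-TBS epoxy ketone
Product: 17 6α-hydroxy-3α,4α-epoxy-5-ketone, via sodium enolate 16 (not isolated)
Conditions: NaN(SiMe3)2 (1.05 equiv), THF, −78 °C; 2-(phenylsulfonyl)-3-phenyloxaziridine; AcOH quench at −78 °C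
Reagents that add atoms: 2-(phenylsulfonyl)-3-phenyloxaziridine, O=S(=O)(N1OC1c1ccccc1)c1ccccc1
Why: In this enolate hydroxylation with an N-sulfonyloxaziridine only C6 can be deprotonated because C4 is quaternary, and oxygen enters anti to the neighbouring C1 side chain to give the 6α alcohol.

Step 10
Reactants: 17 6α-hydroxy-3α,4α-epoxy-5-ketone
Product: 18 cyclohex-4-ene-3α,6α-diol
Conditions: N2H4·H2O, AcOH (cat.), MeOH, 0 °C to rt
Reagents that add atoms: none
Why: In the Wharton transposition hydrazone formation, oxirane opening and loss of N2 move the unsaturation to C4=C5, and the C3–O bond is never broken, so the 3α configuration is retained.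

Step 11
Reactants: 18 cyclohex-4-ene-3α,6α-diol
Product: 19 4α,5α-epoxy-3α,6α-diol
Conditions: VO(acac)2 (cat.), t-BuOOH, CH2Cl2, 0 °C
Reagents that add atoms: tert-butyl hydroperoxide, CC(C)(C)OO
Why: In this hydroxyl-directed epoxidation both allylic hydroxyls lie on the α face and deliver the peroxide there, which sets C4 and C5 as in the target, and the side-chain alkene has no free hydroxyl and stays intact.

Step 12
Reactants: 19 4α,5α-epoxy-3α,6α-diol
Product: 20 4α,5α-epoxycyclohex-2-en-6α-ol
Conditions: Ph2S[OC(CF3)2Ph]2 (1.3 equiv), CH2Cl2, 0 °C to rt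
Reagents that add atoms: none
Why: In this sulfurane-mediated E2 dehydration, ligand exchange is reversible and only the quasi-axial C3 oxygen has an anti-periplanar hydrogen (on C2, C4 being quaternary), so the cis C2=C3 alkene forms and the quasi-equatorial C6 hydroxyl returns on work-up.

Step 13
Reactants: 20 4α,5α-epoxycyclohex-2-en-6α-ol
Product: 21 4α,5α-epoxycyclohex-2-en-6-one
Conditions: 1,1,1-triacetoxy-1,1-dihydro-1,2-benziodoxol-3(1H)-one (DMP), pyridine, CH2Cl2, 0 °C; filtered cold and used crude
Reagents that add atoms: none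
Why: Periodinane oxidation works under neutral buffered conditions, which is needed because the doubly allylic C1–H makes this ketone prone to enolisation followed by oxirane opening to a catechol.

Step 14
Reactants: 21 4α,5α-epoxycyclohex-2-en-6-one; 8 (E)-1-iodo-2-(4-methoxybenzyloxy)ethene
Product: 24 epoxy dialkenyl cyclohexenol (6β-OH; 6α E-enol ether; 1β side chain; 4α,5α-oxirane), via alkenyllithium 22 (not isolated), via alkenylcerium dichloride 23 (not isolated)
Conditions: 8, t-BuLi (2.0 equiv), Et2O, −78 °C; CeCl3, THF, −78 °C; then 21, −78 °C; pH 7 buffer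
Reagents that add atoms: none
Why: In this organocerium 1,2-addition, halogen–lithium exchange with retention and immediate transmetalation give a weakly basic alkenyl reagent that adds faster than it enolises, and it attacks the almost flat ring from the α face opposite the pseudo-axial C1 side chain, which sets C6 with the two alkenyl groups trans.

Step 15
Reactants: 24 epoxy dialkenyl cyclohexenol
Product: 27 ten-membered epoxy dienone (8S; 1(10)-ring-trans; 2Z; cis-4,5-oxirane; 6-ketone), via potassium alkoxide 25 (not isolated), via potassium enolate 26 (not isolated)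
Conditions: KH (1.3 equiv), 18-crown-6 (1.3 equiv), THF, −20 to 0 °C; inverse quench into AcOH/THF at −78 °C
Reagents that add atoms: none
Why: KH forms the crown-separated alkoxide 25, whose charge weakens the doubly allylic C1–C6 bond so that the 1,5-diene C8=C7–C6–C1–C10=C9 undergoes a concerted [3,3] shift (the anionic oxy-Cope rearrangement, well known for trans-1,2-dialkenylcyclohexanols giving cyclodec-5-enones), which forms C8–C9 and gives enolate 26, protonated cold to 27. The ten-membered ring arises by four-atom ring expansion through a six-membered chair transition state and not by end-to-end closure, so no dilution is needed. Because the alkenyl groups are trans and both equatorial, only the chair with the ring bonds C6–C5 and C1–C2 equatorial is within reach, and this gives the ring-trans C1=C10 alkene. Suprafacial bonding at the E enol ether, with its oxygen equatorial, transfers the C1/C6 configuration to 8S. The other 1,5-diene (C8=C7–C6–C1–C2=C3) would have to bridge C8 to C3 across the ring in a boat and should not compete, and Payne migration of the trans epoxy alkoxide is reversible and is drained by the irreversible enolate formation. Loss of 4-methoxybenzyl oxide from the β-alkoxy enolate is held back because the C8–O bond lies in the enolate plane as formed, the temperature stays at or below 0 °C, and the enolate is quenched inversely at −78 °C.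

Step 16
Reactants: 27 ten-membered epoxy dienone; 10 ethyl 3-acetoxy-2-oxopropanoate
Product: 29 C7 aldol adduct (tertiary C11 alcohol; mixture at C7 and C11), via lithium enolate 28 (not isolated)
Conditions: LiN(SiMe3)2 (1.05 equiv), THF, −78 °C; 10 (1.5 equiv), −78 °C; AcOH quench at −78 °C
Reagents that add atoms: none
Why: In this kinetic lithium-enolate aldol addition to the activated ketone of an α-keto ester, C7 is the only enolisable position because C5 is an oxirane carbon, the low temperature suppresses alkoxide loss from C8 and retro-aldol, and C7 and C11 need no control because both become sp2 later.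

Step 17
Reactants: 29 C7 aldol adduct
Product: 31 6,12-γ-lactone with 11-hydroxyl (6S), via hydroxy ester 30 (not isolated)
Conditions: Zn(BH4)2, Et2O, −40 to −10 °C; aq NH4Cl; crude stirred over silica gel in CH2Cl2, rt
Reagents that add atoms: none
Why: In this chelation-controlled reduction of an α,β-epoxy ketone, zinc bridges the carbonyl and oxirane oxygens, the ring body covers the C4 side, and hydride enters from the outer H5 side to give the anti epoxy alcohol (6S), which lactonises onto the ethyl ester.

Step 18
Reactants: 31 6,12-γ-lactone with 11-hydroxyl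
Product: 32 7(11)-butenolide (8-OPMB; 14-OTBS; 13-OAc)
Conditions: SOCl2, pyridine, −30 to 0 °C
Reagents that add atoms: none
Why: Dehydration of the tertiary α-hydroxy lactone through its chlorosulfite can run as an anti E2 or a syn elimination, so both diastereomers react, and it should give the more substituted conjugated C7=C11 alkene while erasing the uncontrolled centres.

Step 19
Reactants: 32 7(11)-butenolide
Product: 33 8-alcohol
Conditions: DDQ, CH2Cl2/pH 7 buffer, 0 °C
Reagents that add atoms: none
Why: Oxidative cleavage of the electron-rich 4-methoxybenzyl ether occurs under neutral conditions that spare the silyl ether, acetate, oxirane and diene.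

Step 20
Reactants: 33 8-alcohol
Product: 34 8-methacrylate
Conditions: methacrylic anhydride, DMAP (cat.), Et3N, CH2Cl2, 0 °C
Reagents that add atoms: methacrylic anhydride, C=C(C)C(=O)OC(=O)C(C)=C
Why: DMAP-catalysed acylation of the only free hydroxyl proceeds with retention at C8, and the low temperature limits translactonisation toward O8.

Step 21
Reactants: 34 8-methacrylate
Product: 35 14-alcohol
Conditions: HF·pyridine, excess pyridine, THF, 0 °C
Reagents that add atoms: none
Why: Buffered fluoride-induced desilylation frees the primary allylic hydroxyl without touching the esters or the acid-sensitive vinyl oxirane.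

Step 22
Reactants: 35 14-alcohol
Product: 36 CNP0207684.1
Conditions: VO(acac)2 (cat.), t-BuOOH, CH2Cl2, −10 °C
Reagents that add atoms: tert-butyl hydroperoxide, CC(C)(C)OO
Why: In this hydroxyl-directed epoxidation the vanadium bound at O14 reaches only the allylic C1=C10 alkene, because C2=C3 is remote and deactivated by the oxirane and the acrylate and butenolide are electron-poor, and it attacks the exposed outer face of the ring-trans alkene in the fold inherited from the chair shift to give 1R,10S.

Compound list
1 | 4-methoxybenzyl alcohol | COc1ccc(CO)cc1 | starting material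
2 | trichloroethylene | ClC=C(Cl)Cl | starting material
3 | dichloroacetylene | ClC#CCl | intermediate
4 | (E)-1,2-dichlorovinyl 4-methoxybenzyl ether | COc1ccc(CO/C(Cl)=C\Cl)cc1 | intermediate
5 | lithium (4-methoxybenzyloxy)acetylide | [Li]C#COCc1ccc(OC)cc1 | intermediate
6 | 4-methoxybenzyl ethynyl ether | C#COCc1ccc(OC)cc1 | intermediate
7 | (E)-2-(4-methoxybenzyloxy)vinylzirconocene chloride | COc1ccc(CO/C=C/[Zr+2]Cl)cc1.c1cc[cH-]c1.c1cc[cH-]c1 | intermediate
8 | (E)-1-iodo-2-(4-methoxybenzyloxy)ethene | COc1ccc(CO/C=C/I)cc1 | intermediate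
9 | ethyl bromopyruvate | CCOC(=O)C(=O)CBr | starting material
10 | ethyl 3-acetoxy-2-oxopropanoate | CCOC(=O)C(=O)COC(C)=O | intermediate
11 | (R)-(−)-carvone | CC1=CC[C@H](CC1=O)C(C)=C | starting material
12 | (R)-10-chlorocarvone | CC1=CC[C@H](CC1=O)C(=C)CCl | intermediate
13 | (R)-10-acetoxycarvone | CC1=CC[C@H](CC1=O)C(=C)COC(C)=O | intermediate
14 | (1R,4R,6R)-4-(3-hydroxyprop-1-en-2-yl)-1-methyl-7-oxabicyclo[4.1.0]heptan-2-one (3α,4α-epoxy-14-hydroxy-5-ketone) | C1C(=O)[C@]2(C)O[C@@H]2C[C@H]1C(=C)CO | intermediate
15 | 14-O-TBS ether of 14 | C1C(=O)[C@]2(C)O[C@@H]2C[C@H]1C(=C)CO[Si](C)(C)C(C)(C)C | intermediate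
16 | sodium C5(O)=C6 enolate of 15 | C1=C([O-])[C@]2(C)O[C@@H]2C[C@H]1C(=C)CO[Si](C)(C)C(C)(C)C.[Na+] | intermediate
17 | 6α-hydroxy-3α,4α-epoxy-5-ketone (hydroxyl trans to the side chain) | O[C@@H]1C(=O)[C@]2(C)O[C@@H]2C[C@H]1C(=C)CO[Si](C)(C)C(C)(C)C | intermediate
18 | 4-methylcyclohex-4-ene-3α,6α-diol with 1β side chain | O[C@@H]1C=C(C)[C@H](O)C[C@H]1C(=C)CO[Si](C)(C)C(C)(C)C | intermediate
19 | 4α,5α-epoxy-3α,6α-diol | O[C@@H]1[C@@H]2O[C@]2(C)[C@H](O)C[C@H]1C(=C)CO[Si](C)(C)C(C)(C)C | intermediate
20 | 4α,5α-epoxycyclohex-2-en-6α-ol | O[C@@H]1[C@@H]2O[C@]2(C)C=C[C@H]1C(=C)CO[Si](C)(C)C(C)(C)C | intermediate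
21 | 4α,5α-epoxycyclohex-2-en-6-one | O=C1[C@@H]2O[C@]2(C)C=C[C@H]1C(=C)CO[Si](C)(C)C(C)(C)C | intermediate
22 | (E)-2-(4-methoxybenzyloxy)vinyllithium | [Li]/C=C/OCc1ccc(OC)cc1 | intermediate
23 | (E)-2-(4-methoxybenzyloxy)vinylcerium dichloride | Cl[Ce](Cl)/C=C/OCc1ccc(OC)cc1 | intermediate
24 | epoxy dialkenyl cyclohexenol (6β-OH, 6α E-enol ether, 1β side chain, 4α,5α-oxirane) | O[C@@]1(/C=C/OCc2ccc(OC)cc2)[C@@H]2O[C@]2(C)C=C[C@H]1C(=C)CO[Si](C)(C)C(C)(C)C | intermediate
25 | potassium alkoxide of 24 | [K+].[O-][C@@]1(/C=C/OCc2ccc(OC)cc2)[C@@H]2O[C@]2(C)C=C[C@H]1C(=C)CO[Si](C)(C)C(C)(C)C | intermediate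
26 | ten-membered potassium C6(O)=C7 enolate (ring-trans) | [K+].[O-]/C1=C\[C@@H](OCc2ccc(OC)cc2)C/C(CO[Si](C)(C)C(C)(C)C)=C/C=C\[C@@]2(C)O[C@@H]12 | intermediate
27 | (8S)-8-(4-methoxybenzyloxy)-14-(TBS-oxy)-cis-4,5-epoxygermacra-1(10)Z,2Z-dien-6-one | COc1ccc(CO[C@H]2C/C(CO[Si](C)(C)C(C)(C)C)=C/C=C\[C@@]3(C)O[C@H]3C(=O)C2)cc1 | intermediate
28 | lithium C6(O)=C7 enolate of 27 | COc1ccc(CO[C@H]2C/C(CO[Si](C)(C)C(C)(C)C)=C/C=C\[C@@]3(C)O[C@H]3C([O-])=C2)cc1.[Li+] | intermediate
29 | C7 aldol adduct, ethyl 3-acetoxy-2-hydroxy-2-(C7-yl)propanoate (mixture at C7 and C11) | COc1ccc(CO[C@H]2C/C(CO[Si](C)(C)C(C)(C)C)=C/C=C\[C@@]3(C)O[C@H]3C(=O)C2C(O)(COC(C)=O)C(=O)OCC)cc1 | intermediate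
30 | (6S)-6-hydroxy ester | COc1ccc(CO[C@H]2C/C(CO[Si](C)(C)C(C)(C)C)=C/C=C\[C@@]3(C)O[C@H]3[C@@H](O)C2C(O)(COC(C)=O)C(=O)OCC)cc1 | intermediate
31 | (6S)-11-hydroxy-6,12-olide | COc1ccc(CO[C@H]2C/C(CO[Si](C)(C)C(C)(C)C)=C/C=C\[C@@]3(C)O[C@H]3[C@H]3OC(=O)C(O)(COC(C)=O)C23)cc1 | intermediate
32 | 13-acetoxy-7(11)-en-6,12-olide, 8-OPMB, 14-OTBS | COc1ccc(CO[C@H]2C/C(CO[Si](C)(C)C(C)(C)C)=C/C=C\[C@@]3(C)O[C@H]3[C@H]3OC(=O)C(COC(C)=O)=C23)cc1 | intermediate
33 | 8-alcohol | O[C@H]1C/C(CO[Si](C)(C)C(C)(C)C)=C/C=C\[C@@]2(C)O[C@H]2[C@H]2OC(=O)C(COC(C)=O)=C12 | intermediate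
34 | 8-methacrylate, 14-OTBS | C=C(C)C(=O)O[C@H]1C/C(CO[Si](C)(C)C(C)(C)C)=C/C=C\[C@@]2(C)O[C@H]2[C@H]2OC(=O)C(COC(C)=O)=C12 | intermediate
35 | 8-methacrylate, 14-alcohol | C=C(C)C(=O)O[C@H]1C/C(CO)=C/C=C\[C@@]2(C)O[C@H]2[C@H]2OC(=O)C(COC(C)=O)=C12 | intermediate
36 | CNP0207684.1, (1R,4R,5S,6S,8S,10S)-13-acetoxy-1,10:4,5-diepoxy-14-hydroxy-8-methacryloyloxygermacra-2Z,7(11)-dien-6,12-olide | C=C(C)C(=O)O[C@H]1C[C@@]2(CO)O[C@@H]2/C=C\[C@@]2(C)O[C@H]2[C@H]2OC(=O)C(COC(C)=O)=C12 | target

Total step count: 22. Longest linear sequence: 18 steps (steps 5–22, from (R)-carvone).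

Steps most likely to fail

1. Step 15. The β-alkoxy enolate may expel 4-methoxybenzyl oxide. The oxirane may migrate along the alkoxide. A stepwise cleavage and recombination may erode the transfer of chirality to C8. The fallback leaves the anionic manifold altogether and sets out from 24. The tertiary alcohol is silylated (Me3SiOTf, 2,6-lutidine, −78 °C) to the trimethylsilyl ether F1. F1 is heated in base-washed glassware in toluene or xylene, so that the same [3,3] shift runs as a neutral siloxy-Cope rearrangement to the ten-membered trimethylsilyl enol ether F2. No free alkoxide or enolate is present at any point. Brief methanolysis (K2CO3 cat., MeOH, −20 °C) then releases the ketone, and the route is rejoined at 27.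

2. Step 14. The E-configured β-alkoxyalkenyllithium may undergo anti elimination to acetylene before transmetalation. The ketone may enolise and aromatise. Attack may also occur on the wrong face. The fallback sets out from 21 and builds the enol ether after the C–C bond has been made. The much less basic HC≡CMgBr/CeCl3 is added at −78 °C to give the ethynyl carbinol F3. Hydroboration with pinacolborane (Cp2Zr(H)Cl cat.) gives the (E)-vinylboronate F4. A stereoretentive Chan–Lam type etherification with excess 1 (Cu(OAc)2, Et3N, air, rt) then delivers the E enol ether, and the route is rejoined at 24.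

3. Step 16. The acidic CH2 of 10 may transfer a proton to the enolate. The tertiary aldolate may revert or shift its acetyl group. The enolate may lose the C8 alkoxide while waiting for a slow addition. The fallback sets out from 27 and replaces the basic enolate by a neutral nucleophile. Trapping (LiN(SiMe3)2, Et3SiCl, −78 °C) gives the triethylsilyl enol ether F5. F5 is added to 10 in a Mukaiyama aldol reaction in which the keto ester is activated by chelation (Cu(OTf)2, 10 mol %, with 2,2'-(propane-2,2-diyl)bis(4-tert-butyl-4,5-dihydrooxazole), CH2Cl2, −78 °C), and this gives the 11-O-triethylsilyl aldol F6. Selective removal of the triethylsilyl group (Et3N·3HF, 0 °C) rejoins the route at 29.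

Further compounds
F1 | step 15 | 6-O-trimethylsilyl ether of 24 | C[Si](C)(C)O[C@@]1(/C=C/OCc2ccc(OC)cc2)[C@@H]2O[C@]2(C)C=C[C@H]1C(=C)CO[Si](C)(C)C(C)(C)C
F2 | step 15 | ten-membered trimethylsilyl enol ether (ring-trans C6=C7) | C[Si](C)(C)O/C1=C\[C@@H](OCc2ccc(OC)cc2)C/C(CO[Si](C)(C)C(C)(C)C)=C/C=C\[C@@]2(C)O[C@@H]12
F3 | step 14 | 6α-ethynyl-6β-carbinol | O[C@@]1(C#C)[C@@H]2O[C@]2(C)C=C[C@H]1C(=C)CO[Si](C)(C)C(C)(C)C
F4 | step 14 | (E)-vinylboronic acid pinacol ester | O[C@@]1(/C=C/B2OC(C)(C)C(C)(C)O2)[C@@H]2O[C@]2(C)C=C[C@H]1C(=C)CO[Si](C)(C)C(C)(C)C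
F5 | step 16 | triethylsilyl enol ether of 27 | COc1ccc(CO[C@H]2C/C(CO[Si](C)(C)C(C)(C)C)=C/C=C\[C@@]3(C)O[C@H]3C(O[Si](CC)(CC)CC)=C2)cc1
F6 | step 16 | 11-O-triethylsilyl ether of 29 | COc1ccc(CO[C@H]2C/C(CO[Si](C)(C)C(C)(C)C)=C/C=C\[C@@]3(C)O[C@H]3C(=O)C2C(O[Si](CC)(CC)CC)(COC(C)=O)C(=O)OCC)cc1
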